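**Assumptions (one line each)**
- Germacrane numbering is used for the target: C1 ketal carbon, C4 ether carbon, C5=C6, C6–O–C12 lactone, C7=C11, C8 tiglate, C10 methine, C13 CH2OAc.
- Routine reagents are commercial and not numbered; step 6 is a two-operation telescope counted as one step.
- The dianion methylation in step 1 is assumed to be trans-selective (dr ≥ 8:1) by analogy with other γ-substituted butyrolactone enolates; this is not a documented result for this acid.

**Retrosynthetic overview**
1. The C1 methyl ketal comes from the C1 hemiketal (MeOH, H+). The hemiketal and the (5E)-ylidene butenolide are both released by acid from a 10-membered keto ester (C6 ketone, cis CO2tBu, C4-OH, C1 ketone).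
2. The 10-membered carbocycle is closed first, at C6–C7, by a Cr-electrocatalytic Nozaki–Hiyama–Kishi macrocyclisation of a vinyl iodide onto an aldehyde. The butenolide and the bridging THF ketal form afterwards in one acid step.
3. The seco chain is joined at C1–C2 by adding an organocerium (C2–C6, carrying C4) to a γ-lactone (C1, C7–C14, carrying C8 and C10).
4. The C2–C6 piece comes from (R)-linalool by ozonolysis and a photochemical alkoxy-radical fragmentation. The lactone comes from (S)-5-oxotetrahydrofuran-2-carboxylic acid by trans-methylation, then ynoate formation and iodo-aldol.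

**Route**

Step 1
Reactants: 1, (S)-5-oxotetrahydrofuran-2-carboxylic acid
Product: 2, (2S,4R)-4-methyl-5-oxotetrahydrofuran-2-carboxylic acid (trans)
Conditions: LDA (2.2 equiv), THF, −78 °C; MeI, −78 → −40 °C; H3O+
Reagents that add atoms: iodomethane, CI
Why: Alkylation of the carboxylate/lactone-enolate dianion; MeI approaches anti to the C8 carboxylate, so C8 (S, bought) sets C10 (R) as the 2,4-trans lactone.

Step 2
Reactants: 2
Product: 3, tert-butyl 3-[(2S,4R)-4-methyl-5-oxooxolan-2-yl]-3-oxopropanoate
Conditions: CDI, THF, rt; then Mg(O2CCH2CO2tBu)2, rt → 40 °C; aq. citric acid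
Reagents that add atoms: mono-tert-butyl malonate (Mg salt), OC(=O)CC(=O)OC(C)(C)C
Why: Masamune–Brooks decarboxylative Claisen homologation of the acyl imidazolide under near-neutral conditions, so the lactone and the C8/C10 centres are untouched.

Step 3
Reactants: 3
Product: 4, tert-butyl 3-[(2S,4R)-4-methyl-5-oxooxolan-2-yl]prop-2-ynoate
Conditions: LiHMDS (1.05 equiv), Tf2O, THF, −78 °C; then LiHMDS (1.05 equiv), −78 °C
Reagents that add atoms: none
Why: β-Keto ester → (Z)-enol triflate → anti-E2 loss of TfOH gives the conjugated ynoate; the vinylic α-H is removed far faster than the lactone α-H at −78 °C.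

Step 4
Reactants: 4
Product: 5, tert-butyl (2Z)-2-(hydroxymethyl)-3-iodo-3-[(2S,4R)-4-methyl-5-oxooxolan-2-yl]prop-2-enoate
Conditions: MgI2 (1.5 equiv), monomeric CH2O (from paraformaldehyde), CH2Cl2, 0 °C
Reagents that add atoms: magnesium iodide, [Mg+2].[I-].[I-]; formaldehyde, C=O
Why: MgI2 halo-aldol (β-iodo Baylis–Hillman): iodide adds at C7, the β-iodo allenolate is trapped at C11 by CH2O anti to iodine, giving the Z isomer (I cis to CO2tBu) and installing C13.

Step 5
Reactants: 6, (R)-(−)-linalool
Product: 7, (5R)-5-ethenyl-5-methyloxolan-2-ol (anomer mixture)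
Conditions: O3 (1.0 equiv), CH2Cl2/MeOH, −78 °C; Me2S
Reagents that add atoms: ozone, [O-][O+]=O
Why: Chemoselective ozonolysis of the electron-rich trisubstituted alkene; the aldehyde closes onto the tertiary OH as the lactol, and the C4 stereocentre is untouched.

Step 6
Reactants: 7
Product: 9, (3R)-5-iodo-3-methylpent-1-en-3-ol, via 8, (3R)-5-iodo-3-methylpent-1-en-3-yl formate (not isolated)
Conditions: PhI(OAc)2, I2, CH2Cl2, visible light, 20 °C; then K2CO3, MeOH, 0 °C
Reagents that add atoms: iodine, II
Why: Suárez hypoiodite photolysis: the anomeric alkoxy radical undergoes β-scission of C1–C2, the primary C2 radical is trapped by iodine and the formate is then methanolysed; C4 is not involved.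

Step 7
Reactants: 9 and 5
Product: 10, tert-butyl (2Z,4S,6R,10R)-4,10-dihydroxy-2-(hydroxymethyl)-3-iodo-6,10-dimethyl-7-oxododeca-2,11-dienoate (in equilibrium with its lactols)
Conditions: 9: n-BuLi (1 equiv) then t-BuLi (2 equiv), Et2O, −78 °C; CeCl3, THF, −78 °C; add 5 (pre-treated with LiHMDS, 1 equiv), −78 °C; aq. NH4Cl
Reagents that add atoms: none (fragment union)
Why: I/Li exchange, transmetalation to cerium and 1,2-addition to the γ-lactone give a stable lactolate (single addition); the non-basic organocerium should spare the vinyl iodide, the hindered tert-butyl enoate and the C10–H, forming the C1–C2 bond and the C1 ketone.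

Step 8
Reactants: 10
Product: 11, tert-butyl (2Z,4S,6R,10R)-2-(acetoxymethyl)-4,10-dihydroxy-3-iodo-6,10-dimethyl-7-oxododeca-2,11-dienoate
Conditions: AcCl (1.05 equiv), 2,4,6-collidine, CH2Cl2, −78 °C
Reagents that add atoms: acetyl chloride, CC(=O)Cl
Why: Kinetically selective acylation of the primary allylic C13-OH over the hindered secondary C8-OH and tertiary C4-OH.

Step 9
Reactants: 11
Product: 12, tert-butyl (2Z,4S,6R,10R)-2-(acetoxymethyl)-10-hydroxy-3-iodo-6,10-dimethyl-4-[(E)-2-methylbut-2-enoyloxy]-7-oxododeca-2,11-dienoate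
Conditions: tigloyl chloride, Et3N, DMAP, CH2Cl2, 0 °C → rt
Reagents that add atoms: tigloyl chloride, C/C=C(\C)C(=O)Cl
Why: DMAP-catalysed esterification of the only remaining acylable (secondary C8) hydroxyl; the tertiary C4-OH is inert and the C8 configuration is retained.

Step 10
Reactants: 12
Product: 13, tert-butyl (2Z,4S,6R,10R)-2-(acetoxymethyl)-10,12-dihydroxy-3-iodo-6,10-dimethyl-4-[(E)-2-methylbut-2-enoyloxy]-7-oxododec-2-enoate
Conditions: 9-BBN (2.2 equiv), THF, 0 °C → rt; then aq. H2O2, pH 7 buffer, 0 °C
Reagents that add atoms: hydrogen peroxide, OO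
Why: Anti-Markovnikov hydroboration–oxidation of the only unhindered, electron-rich alkene (the C5=C6 vinyl); the enoates and vinyl iodide are inert to 9-BBN and the ketone reacts much more slowly.

Step 11
Reactants: 13
Product: 14, tert-butyl (2Z,4S,6R,10R)-2-(acetoxymethyl)-10-hydroxy-3-iodo-6,10-dimethyl-4-[(E)-2-methylbut-2-enoyloxy]-7,12-dioxododec-2-enoate
Conditions: TEMPO (10 mol %), PhI(OAc)2, CH2Cl2, rt
Reagents that add atoms: none
Why: TEMPO/PhI(OAc)2 oxidises the primary alcohol selectively to the C6 aldehyde without touching the tertiary alcohol.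

Step 12
Reactants: 14
Product: 15, ten-membered carbocycle (germacrane numbering): C1 ketone, C4(R) tertiary OH/Me, C6-OH (epimer mixture), exocyclic C7=C11 bearing CH2OAc and CO2tBu (CO2tBu cis to C6), C8(S)-OTig, C10(R)-Me
Conditions: CrCl2 (20 mol %), NiCl2·glyme/neocuproine (5 mol %), Cp2ZrCl2 (1.5 equiv), LiCl, DMF, Al(+) | Ni foam(−), constant current, syringe-pump addition of 14 (final 2 mM), rt
Reagents that add atoms: none
Why: Proposed new method: a Cr-electrocatalytic Nozaki–Hiyama–Kishi macrocyclisation — cathodic reduction keeps Cr(II)/Ni(0) at low steady state, Ni(0) inserts into the electron-poor tetrasubstituted C7–I bond, transmetalation gives a vinyl–Cr(III) that adds to the Cr-bound C6 aldehyde with retention of alkene geometry, and Cp2ZrCl2 frees Cr from the alkoxide for turnover; catalytic Cr should spare the β-hydroxy aldehyde, and the new C6 centre is erased in step 13. The closest known reactions are stoichiometric CrCl2/NiCl2 NHK macrocyclisations and intermolecular electrochemical NHK couplings; neither has been shown for a β-iodo enoate closing a 10-membered carbocycle.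

Step 13
Reactants: 15
Product: 16, the corresponding C6 ketone (a ten-membered 4-oxo-2-enoate with C6=O cis to CO2tBu)
Conditions: Dess–Martin periodinane, NaHCO3, CH2Cl2, 0 °C → rt
Reagents that add atoms: none
Why: Dess–Martin oxidation of the secondary allylic alcohol raises C6 to the oxidation level of the enol lactone; the tertiary C4-OH cannot be oxidised.

Step 14
Reactants: 16
Product: 17, (1S,4R,8S,10R)-1-hydroxy hemiketal (1-O-desmethyl-vernolide-B)
Conditions: TFA/CH2Cl2 (1:4), 0 °C → rt, short reaction time
Reagents that add atoms: none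
Why: Acid cleaves the tert-butyl ester; the cis keto acid closes to the γ-hydroxybutenolide and dehydrates towards C5, while C4-OH adds across the ring to the C1 ketone. The ring forces C4 and C7 cis on C5=C6 (5E), and the cis-only O-bridge lets C4 (from linalool) fix C1 as S.

Step 15
Reactants: 17
Product: 18, vernolide-B
Conditions: CSA (cat.), MeOH, rt
Reagents that add atoms: methanol, CO
Why: Acid-catalysed hemiketal → methyl ketal exchange at C1; the bridged skeleton leaves only one position for the methoxy group, so the C1 configuration is retained.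

**Compound list**

1 | (S)-5-oxotetrahydrofuran-2-carboxylic acid | OC(=O)[C@@H]1CCC(=O)O1 | starting material
2 | (2S,4R)-4-methyl-5-oxotetrahydrofuran-2-carboxylic acid | OC(=O)[C@@H]1C[C@@H](C)C(=O)O1 | intermediate
3 | tert-butyl 3-[(2S,4R)-4-methyl-5-oxooxolan-2-yl]-3-oxopropanoate | CC(C)(C)OC(=O)CC(=O)[C@@H]1C[C@@H](C)C(=O)O1 | intermediate
4 | tert-butyl 3-[(2S,4R)-4-methyl-5-oxooxolan-2-yl]prop-2-ynoate | CC(C)(C)OC(=O)C#C[C@@H]1C[C@@H](C)C(=O)O1 | intermediate
5 | tert-butyl (2Z)-2-(hydroxymethyl)-3-iodo-3-[(2S,4R)-4-methyl-5-oxooxolan-2-yl]prop-2-enoate | CC(C)(C)OC(=O)/C(CO)=C(\I)[C@@H]1C[C@@H](C)C(=O)O1 | intermediate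
6 | (R)-(−)-linalool | C=C[C@](C)(O)CCC=C(C)C | starting material
7 | (5R)-5-ethenyl-5-methyloxolan-2-ol | C=C[C@@]1(C)CCC(O)O1 | intermediate
8 | (3R)-5-iodo-3-methylpent-1-en-3-yl formate | C=C[C@](C)(OC=O)CCI | intermediate (not isolated)
9 | (3R)-5-iodo-3-methylpent-1-en-3-ol | C=C[C@](C)(O)CCI | intermediate
10 | tert-butyl (2Z,4S,6R,10R)-4,10-dihydroxy-2-(hydroxymethyl)-3-iodo-6,10-dimethyl-7-oxododeca-2,11-dienoate | C=C[C@](C)(O)CCC(=O)[C@H](C)C[C@H](O)/C(I)=C(\CO)C(=O)OC(C)(C)C | intermediate
11 | C13 acetate of 10 | C=C[C@](C)(O)CCC(=O)[C@H](C)C[C@H](O)/C(I)=C(\COC(C)=O)C(=O)OC(C)(C)C | intermediate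
12 | C13 acetate, C8 tiglate | C=C[C@](C)(O)CCC(=O)[C@H](C)C[C@H](OC(=O)/C(C)=C/C)/C(I)=C(\COC(C)=O)C(=O)OC(C)(C)C | intermediate
13 | C6 primary alcohol | OCC[C@](C)(O)CCC(=O)[C@H](C)C[C@H](OC(=O)/C(C)=C/C)/C(I)=C(\COC(C)=O)C(=O)OC(C)(C)C | intermediate
14 | C6 aldehyde | O=CC[C@](C)(O)CCC(=O)[C@H](C)C[C@H](OC(=O)/C(C)=C/C)/C(I)=C(\COC(C)=O)C(=O)OC(C)(C)C | intermediate
15 | ten-membered C6 carbinol | CC(=O)OC/C(C(=O)OC(C)(C)C)=C1/C(O)C[C@](C)(O)CCC(=O)[C@H](C)C[C@@H]1OC(=O)/C(C)=C/C | intermediate
16 | ten-membered C6 ketone | CC(=O)OC/C(C(=O)OC(C)(C)C)=C1/C(=O)C[C@](C)(O)CCC(=O)[C@H](C)C[C@@H]1OC(=O)/C(C)=C/C | intermediate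
17 | 1-O-desmethyl-vernolide-B (C1 hemiketal) | C/C=C(\C)C(=O)O[C@H]1C[C@@H](C)[C@]2(O)CC[C@](C)(/C=C3/OC(=O)C(COC(C)=O)=C31)O2 | intermediate
18 | vernolide-B | C/C=C(\C)C(=O)O[C@H]1C[C@@H](C)[C@]2(OC)CC[C@](C)(/C=C3/OC(=O)C(COC(C)=O)=C31)O2 | target

**Totals**
- Total steps: 15 (step 6 telescopes two operations).
- Longest linear sequence: 13 (1 → 18 through steps 1–4 and 7–15); the linalool branch is 2 steps (5–6).

**Three steps most likely to fail**
1. Step 12 (proposed electrochemical NHK macrocyclisation): the hindered vinyl iodide, the allylic esters and the 10-membered ring may defeat it. Fallback (known chemistry, different bond logic): close the same C6–C7 bond by intramolecular Pd(0) Heck reaction of 12 (vinyl iodide onto its own terminal vinyl), then TFA, iodolactonisation (I2, NaHCO3) and DBU dehydroiodination to the ylidene butenolide, then step 15. This also removes steps 10, 11 and 13.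
2. Step 7 (organocerium addition to the lactone beside a vinyl iodide and enoate): chemoselectivity may be poor. Fallback: reverse the order — add the dilithio reagent from 9 to the silyl-protected, α-methylated (S)-5-(hydroxymethyl)butyrolactone, which has no competing electrophile, protect C8-OH, and then build the iodo-enoate from C7 (desilylation, oxidation, Ohira–Bestmann alkynylation, carboxylation, MgI2/CH2O).
3. Step 1 (dianion methylation, dr and C8 integrity unproven): Fallback: start from (S)-5-(trityloxymethyl)dihydrofuran-2(3H)-one, use the established trans-selective LDA/MeI alkylation of that ether, then detritylate and oxidise the primary alcohol to acid 2.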